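## The problem

The target 22 is an achiral bibenzyl, so the difficulty is regiochemical and not stereochemical. Ring A is numbered here C1 (OMe), C2 (H), C3 (OH), C4 (4-hydroxybenzyl), C5 (ethylene bridge), C6 (4-hydroxybenzyl). Ring B carries the bridge, a 4-hydroxybenzyl group ortho to it, and a hydroxyl para to that benzyl group. Ring A is the hard part: five contiguous substituents, a bridge flanked by two identical benzyl groups, and two oxygens that differ only by one methyl group. Electrophilic substitution on a 5-alkylresorcinol cannot reliably tell C4 from C6 or O1 from O3. The five phenols need protection that can be removed without touching the C1 methyl ether, which points to benzyl ethers. The three diarylmethane CH2 groups sit between electron-rich rings and are prone to oxidation and to acid-induced Friedel–Crafts chemistry, so late strong oxidants and Lewis acids are to be avoided. The feature that opens the route is that C1(OMe)–C2(H)–C3(O) together with the C6 benzyl group maps onto an acetoacetate-derived 1,3-dioxygenated butadiene whose two oxygens are different from the start, while C4 and C5 map onto an alkyne. If the C4 benzyl group is carried as an aroyl group, that alkyne is an ynone. It is then activated, and polarized so that the bridge-bearing carbon is the electrophilic one. The aroyl group ends ortho to the new hydroxyl and para to the methoxyl, which makes its later reduction to CH2 easy.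

## Retrosynthesis

**22 from 20.** No skeletal bond is cut. The C4 methylene is traced back to a diaryl ketone and the five phenols to four benzyl ethers plus the free C3 hydroxyl of 20. Benzyl is chosen over methyl (indistinguishable from the C1 methoxyl) and over silyl (less robust through organolithium and palladium steps). The ketone is what activates the alkyne in the ring-forming step. The forward reaction asks for one hydrogenation over palladium under acid that removes the carbonyl oxygen and all four benzyl groups, passing through the debenzylated ketone 21.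

**20 from 17 and 11.** The ring A bonds C6–C5 and C3–C4 are cut, which opens ring A into diene 17 and ynone 11. This pairing puts both oxygens and the C6 benzyl group on the diene, where methoxyl (enol ether) and hydroxyl (former ester carbonyl) are already distinct. It puts the bridge and the acyl group on the alkyne, whose polarization fixes the orientation. Other pairings of ring A bonds would place no activating group on the two-carbon partner or would require the oxygens to be differentiated later. Both precursors are open-chain and carry no ring A at all. The forward reaction must be a regioselective [4+2] cycloaddition followed by loss of methanol (via 18) and of the silyl group (via 19).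

**11 from 9 and 10.** The bond between the carbonyl carbon and the alkyne carbon is cut, giving terminal alkyne 9 and acid chloride 10. Acylation of the alkyne under palladium–copper catalysis reaches the ynone in one step. Acetylide addition to an aldehyde followed by oxidation would need two. The forward step must tolerate benzyl ethers and must not add amine to the product ynone, so a tertiary amine base is used.

**9 from 5 and 6.** The central CH2–CH2 bond of the bridge is cut. Benzylic bromide 5 is a good SN2 electrophile, and silylpropyne 6, after lithiation to 7, is a three-carbon nucleophile whose silyl group directs attack to the propargylic position. Alkylation gives 8 and desilylation gives 9. Cross-coupling of a ring B aryl triflate with a homopropargyl metal reagent was the neighbouring cut. It needs a reagent that must itself be prepared. Bromide 5 comes from aldehyde 3 by reduction to alcohol 4 and bromination.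

**3 from 1 and 2.** The aryl–CH2 bond of the ring B diarylmethane is cut. Boronic acid 1 already has the formyl group and the protected oxygen in the correct 1,2,4-relationship. Benzyl chloride 2 supplies the 4-(benzyloxy)benzyl unit and is used a second time for the diene. Friedel–Crafts benzylation of a phenol would give regioisomers and is incompatible with benzyl ethers. The forward reaction is an sp2–sp3 Suzuki–Miyaura coupling that leaves the aldehyde untouched.

**17 from 12 and 2.** The diene is traced through enoate 15 and keto ester 14 to methyl acetoacetate 12 and chloride 2. The only carbon–carbon bond cut is the one made by γ-alkylation of dianion 13. O-Methylation of 14 fixes the future C1 methoxyl. γ-Deprotonation of 15 to dienolate 16 and O-silylation give the mixed ketene acetal 17. Each step is a standard operation on acetoacetate.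

## Roads not taken

**Alternative 1:** The three aryl–CH bonds to the 4-oxyphenyl rings are cut at once. A core trialdehyde A2 (formyl groups at C4 and C6 of ring A and ortho to the bridge on ring B, phenols as benzyl ethers) would take up three equivalents of 4-(benzyloxy)phenylmagnesium bromide A3 to give the tris(diarylcarbinol) A1. One hydrogenolysis would then remove the three benzylic hydroxyls and the benzyl ethers.
- Merits: all three arms come from one cheap reagent, and Grignard addition to aldehydes is more predictable than a crowded cycloaddition. In that respect this road is the safer one.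
- Weak points: the problem is moved into A2 and not solved. The bibenzyl must be assembled first, and ring A must then be formylated twice ortho to the bridge, the second time on a ring deactivated by the first formyl group. The OMe/OH distinction has to be carried from the very beginning on a resorcinol whose two oxygens sit in nearly identical surroundings. A1 is a diastereomer mixture that is hard to characterize.
- Comparison: the chosen plan has a less certain key step. In return it builds ring A with all five substituents and both oxygens differentiated in one operation, with a shorter linear sequence.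

**Alternative 2:** The two bonds joining the bridge to the rings are cut. A ring A aryllithium A5 and vinylboronic acid pinacol ester A7 would form an ate complex. Coupling with the ring B triflate A6 under Pd(OAc)2 and a ferrocenyl bisphosphine would induce a 1,2-aryl shift and give the α-boryl bibenzyl A4.
- Merits: the late stage is highly convergent and modular, and in that respect better than the chosen plan.
- Weak points: A5 is a fully substituted ring A that must be made first, with a metalated carbon between two benzyl groups whose CH2 protons are acidic. A di-ortho-substituted aryl group is a poor migrating group. The reaction creates a boron-bearing stereocentre that the target does not need, so a protodeboronation step is added before debenzylation.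
- Comparison: the chosen plan is less convergent at the end. What it offers is a direct answer to the ring A substitution pattern, which this road leaves open.

**Alternative 3:** The C1–C2 bond of ring A is cut at the cyclohexane-1,3-dione level. KOtBu would cyclize δ-keto ester A9 by Claisen condensation to dione A8. Mono-O-methylation and dehydrogenation would give ring A.
- Merits: the condensation is robust. Because A8 is symmetric, either oxygen may be methylated, so the OMe/OH problem disappears; this is more elegant than relying on the elimination mode of a ketal.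
- Weak points: A9 has three contiguous substituted carbons and needs a Michael addition between hindered partners. A8 is a diastereomer mixture. The dehydrogenation to the arene must be done in the presence of benzyl ethers and of oxidation-prone electron-rich diarylmethane CH2 groups.
- Comparison: the chosen plan reaches the aromatic oxidation level directly and needs no oxidant at any stage.

Key step: step 10

Remark on the chemistry: diene 17 is assumed to form mainly as the 1Z,3Z isomer. The geometry at its ketene acetal end does not affect the product, because that carbon becomes aromatic.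

## Route

Step 1
Reactants: 1 [4-(benzyloxy)-2-formylphenyl]boronic acid; 2 4-(benzyloxy)benzyl chloride
Product: 3 5-(benzyloxy)-2-[4-(benzyloxy)benzyl]benzaldehyde
Conditions: Pd(OAc)2 (2 mol %), PPh3 (4 mol %), K3PO4, toluene/H2O 20:1, 80 °C
Reagents that add atoms: none
Why: Suzuki–Miyaura sp2–sp3 coupling; zerovalent palladium formed in situ inserts into the benzylic C–Cl bond, the benzylpalladium has no β-hydrogen, and the aldehyde and benzyl ethers are inert; little water is used because the electron-rich benzyl chloride solvolyses easily.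

Step 2
Reactants: 3 5-(benzyloxy)-2-[4-(benzyloxy)benzyl]benzaldehyde
Product: 4 {5-(benzyloxy)-2-[4-(benzyloxy)benzyl]phenyl}methanol
Conditions: NaBH4, MeOH/THF, 0 °C
Reagents that add atoms: none
Why: Borohydride reduction of an aryl aldehyde; nothing else in the molecule is reducible under these conditions.

Step 3
Reactants: 4 {5-(benzyloxy)-2-[4-(benzyloxy)benzyl]phenyl}methanol
Product: 5 4-(benzyloxy)-1-[4-(benzyloxy)benzyl]-2-(bromomethyl)benzene
Conditions: CBr4, PPh3, CH2Cl2, 0 °C → rt
Reagents that add atoms: carbon tetrabromide, BrC(Br)(Br)Br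
Why: Appel bromination under neutral conditions, chosen so that no strong acid meets the benzyl ethers or the electron-rich diarylmethane; the bromide is meta to the ether oxygen and should be stable enough to isolate.

Step 4
Reactants: 5 4-(benzyloxy)-1-[4-(benzyloxy)benzyl]-2-(bromomethyl)benzene; 6 trimethyl(prop-1-yn-1-yl)silane
Product: 8 (4-{5-(benzyloxy)-2-[4-(benzyloxy)benzyl]phenyl}but-1-yn-1-yl)trimethylsilane, via 3-(trimethylsilyl)prop-2-yn-1-yllithium 7 (not isolated)
Conditions: 6, n-BuLi, THF, −78 °C; then 5, −78 °C → rt
Reagents that add atoms: none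
Why: SN2 alkylation of a silyl-substituted propargyllithium by a benzylic bromide; the bulky silyl group directs attack to the CH2 terminus (propargylic and not allenic product) and the low temperature suppresses deprotonation of the diarylmethane CH2.

Step 5
Reactants: 8 (4-{5-(benzyloxy)-2-[4-(benzyloxy)benzyl]phenyl}but-1-yn-1-yl)trimethylsilane
Product: 9 4-(benzyloxy)-1-[4-(benzyloxy)benzyl]-2-(but-3-yn-1-yl)benzene
Conditions: K2CO3, MeOH/THF, rt
Reagents that add atoms: none
Why: Methanolysis of the alkynyl C–Si bond (protodesilylation), which is selective for silicon on sp carbon.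

Step 6
Reactants: 9 4-(benzyloxy)-1-[4-(benzyloxy)benzyl]-2-(but-3-yn-1-yl)benzene; 10 4-(benzyloxy)benzoyl chloride
Product: 11 5-{5-(benzyloxy)-2-[4-(benzyloxy)benzyl]phenyl}-1-[4-(benzyloxy)phenyl]pent-2-yn-1-one
Conditions: PdCl2(PPh3)2 (2 mol %), CuI (4 mol %), Et3N, THF, rt
Reagents that add atoms: none
Why: Sonogashira-type acylation of a terminal alkyne; the copper acetylide transfers the alkynyl group to the acylpalladium chloride and reductive elimination gives the ynone, while the tertiary amine cannot add to the product.

Step 7
Reactants: 12 methyl acetoacetate; 2 4-(benzyloxy)benzyl chloride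
Product: 14 methyl 5-[4-(benzyloxy)phenyl]-3-oxopentanoate, via acetoacetate dianion 13 (not isolated)
Conditions: NaH, THF, 0 °C; n-BuLi, 0 °C; then 2, 0 °C → rt; aq NH4Cl
Reagents that add atoms: none
Why: γ-Alkylation of the acetoacetate dianion; the second deprotonation creates the more reactive terminal carbanion, which alone attacks the benzylic chloride.

Step 8
Reactants: 14 methyl 5-[4-(benzyloxy)phenyl]-3-oxopentanoate
Product: 15 methyl (2E)-5-[4-(benzyloxy)phenyl]-3-methoxypent-2-enoate
Conditions: HC(OMe)3, H2SO4 (cat.), MeOH, rt
Reagents that add atoms: trimethyl orthoformate, COC(OC)OC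
Why: Acid-catalysed enol ether formation from a β-keto ester with the orthoformate as methyl donor and water scavenger; conjugation with the ester favours the 2E enoate, in which the C4 methylene lies syn to the ester carbonyl as the next step requires.

Step 9
Reactants: 15 methyl (2E)-5-[4-(benzyloxy)phenyl]-3-methoxypent-2-enoate
Product: 17 {[(1Z,3Z)-5-[4-(benzyloxy)phenyl]-1,3-dimethoxypenta-1,3-dien-1-yl]oxy}trimethylsilane, via lithium dienolate 16 (not isolated)
Conditions: LDA, THF, −78 °C; TMSCl, −78 °C → rt; filtration through Celite under Ar (pentane), used crude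
Reagents that add atoms: chlorotrimethylsilane, C[Si](C)(C)Cl
Why: Carbonyl-directed γ-deprotonation of a β-alkoxy enoate and O-silylation of the extended enolate, the standard preparation of 1-alkoxy-1-silyloxy-3-alkoxy dienes; the 3Z isomer, with the benzyl group turned away from the diene, is expected to predominate and is the one that can adopt the reactive s-cis form.

Step 10
Reactants: 17 {[(1Z,3Z)-5-[4-(benzyloxy)phenyl]-1,3-dimethoxypenta-1,3-dien-1-yl]oxy}trimethylsilane; 11 5-{5-(benzyloxy)-2-[4-(benzyloxy)benzyl]phenyl}-1-[4-(benzyloxy)phenyl]pent-2-yn-1-one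
Product: 20 [4-(benzyloxy)phenyl]{3-[4-(benzyloxy)benzyl]-2-(2-{5-(benzyloxy)-2-[4-(benzyloxy)benzyl]phenyl}ethyl)-6-hydroxy-4-methoxyphenyl}methanone, via cyclohexadiene ketal 18 (not isolated), via aryl silyl ether 19 (not isolated)
Conditions: 17 (2.5 equiv), toluene, 90–110 °C, sealed tube; then 1 M HCl, THF, 0 °C → rt
Reagents that add atoms: none
Why: The electron-rich ketene silyl acetal diene 17 and the electron-poor ynone 11 should combine in a normal-demand, strongly asynchronous Diels–Alder reaction in which the benzyl-bearing diene terminus bonds first to the ynone β-carbon and the ketene acetal carbon then bonds to the α-carbon, giving the cyclohexa-1,4-diene ketal 18. The closest known reaction type is the cycloaddition of 1-alkoxy-1-silyloxy-3-alkoxybutadienes to acetylenic ketones and esters with in-situ aromatization to resorcinol monoethers. Ring A is closed by this intermolecular [4+2] cycloaddition, which forms C6–C5 and C3–C4 in one operation. The two sp3 centres of 18 are transient and are erased when the mixed ketal loses methanol across the ring to give the aryl silyl ether 19, so no stereocentre has to be controlled. The dilute acid then cleaves the labile O–Si bond of 19, or of any surviving 18 (whose hemiketal then collapses with loss of methanol), so that the oxygen kept at C3 is the one that carried silicon and ends as a phenol hydrogen-bonded to the aroyl carbonyl. The step needs regioselectivity, and the partners secure it electronically: the largest HOMO coefficient of 17 lies on the carbon remote from the ketene acetal and the largest LUMO coefficient of 11 on the β-carbon that carries the bridge. It also needs an s-cis diene, which the 3Z geometry provides, and the excess of 17 compensates for its partial hydrolysis back to 15.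

Step 11
Reactants: 20 [4-(benzyloxy)phenyl]{3-[4-(benzyloxy)benzyl]-2-(2-{5-(benzyloxy)-2-[4-(benzyloxy)benzyl]phenyl}ethyl)-6-hydroxy-4-methoxyphenyl}methanone
Product: 22 2,4-bis(4-hydroxybenzyl)-3-{2-[5-hydroxy-2-(4-hydroxybenzyl)phenyl]ethyl}-5-methoxyphenol, via debenzylated ketone 21 (not isolated)
Conditions: H2 (3 bar), 10% Pd/C, EtOAc/AcOH 1:1, HClO4 (cat.), 25–50 °C
Reagents that add atoms: none
Why: Catalytic hydrogenolysis; the four benzyl ethers should cleave first to give 21, and under acid the diaryl ketone is then reduced and its doubly benzylic C–O bond, stabilized by the ortho-hydroxyl and para-methoxyl of ring A and the para-hydroxyl of the other ring, is hydrogenolysed to CH2; the methyl ether and the arene rings are not touched by palladium under these conditions.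

## Compound list

1 | [4-(benzyloxy)-2-formylphenyl]boronic acid | O=Cc1cc(OCc2ccccc2)ccc1B(O)O | starting material
2 | 4-(benzyloxy)benzyl chloride | ClCc1ccc(OCc2ccccc2)cc1 | starting material
3 | 5-(benzyloxy)-2-[4-(benzyloxy)benzyl]benzaldehyde | O=Cc1cc(OCc2ccccc2)ccc1Cc1ccc(OCc2ccccc2)cc1 | intermediate
4 | {5-(benzyloxy)-2-[4-(benzyloxy)benzyl]phenyl}methanol | OCc1cc(OCc2ccccc2)ccc1Cc1ccc(OCc2ccccc2)cc1 | intermediate
5 | 4-(benzyloxy)-1-[4-(benzyloxy)benzyl]-2-(bromomethyl)benzene | BrCc1cc(OCc2ccccc2)ccc1Cc1ccc(OCc2ccccc2)cc1 | intermediate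
6 | trimethyl(prop-1-yn-1-yl)silane | CC#C[Si](C)(C)C | starting material
7 | [3-(trimethylsilyl)prop-2-yn-1-yl]lithium | [Li]CC#C[Si](C)(C)C | intermediate (not isolated)
8 | (4-{5-(benzyloxy)-2-[4-(benzyloxy)benzyl]phenyl}but-1-yn-1-yl)trimethylsilane | C[Si](C)(C)C#CCCc1cc(OCc2ccccc2)ccc1Cc1ccc(OCc2ccccc2)cc1 | intermediate
9 | 4-(benzyloxy)-1-[4-(benzyloxy)benzyl]-2-(but-3-yn-1-yl)benzene | C#CCCc1cc(OCc2ccccc2)ccc1Cc1ccc(OCc2ccccc2)cc1 | intermediate
10 | 4-(benzyloxy)benzoyl chloride | O=C(Cl)c1ccc(OCc2ccccc2)cc1 | starting material
11 | 5-{5-(benzyloxy)-2-[4-(benzyloxy)benzyl]phenyl}-1-[4-(benzyloxy)phenyl]pent-2-yn-1-one | O=C(C#CCCc1cc(OCc2ccccc2)ccc1Cc1ccc(OCc2ccccc2)cc1)c1ccc(OCc2ccccc2)cc1 | intermediate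
12 | methyl acetoacetate | COC(=O)CC(C)=O | starting material
13 | sodium lithium dianion of methyl acetoacetate | [CH2-]C(=O)[CH-]C(=O)OC.[Na+].[Li+] | intermediate (not isolated)
14 | methyl 5-[4-(benzyloxy)phenyl]-3-oxopentanoate | COC(=O)CC(=O)CCc1ccc(OCc2ccccc2)cc1 | intermediate
15 | methyl (2E)-5-[4-(benzyloxy)phenyl]-3-methoxypent-2-enoate | COC(=O)/C=C(/OC)CCc1ccc(OCc2ccccc2)cc1 | intermediate
16 | lithium (1E,3Z)-5-[4-(benzyloxy)phenyl]-1,3-dimethoxypenta-1,3-dien-1-olate | CO/C([O-])=C/C(OC)=C/Cc1ccc(OCc2ccccc2)cc1.[Li+] | intermediate (not isolated)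
17 | {[(1Z,3Z)-5-[4-(benzyloxy)phenyl]-1,3-dimethoxypenta-1,3-dien-1-yl]oxy}trimethylsilane | CO/C(O[Si](C)(C)C)=C/C(OC)=C/Cc1ccc(OCc2ccccc2)cc1 | intermediate
18 | [4-(benzyloxy)phenyl]{3-[4-(benzyloxy)benzyl]-2-(2-{5-(benzyloxy)-2-[4-(benzyloxy)benzyl]phenyl}ethyl)-4,6-dimethoxy-6-(trimethylsilyloxy)cyclohexa-1,4-dien-1-yl}methanone (diastereomer mixture, both centres lost on aromatization) | COC1=CC(OC)(O[Si](C)(C)C)C(C(=O)c2ccc(OCc3ccccc3)cc2)=C(CCc2cc(OCc3ccccc3)ccc2Cc2ccc(OCc3ccccc3)cc2)C1Cc1ccc(OCc2ccccc2)cc1 | intermediate (not isolated)
19 | [4-(benzyloxy)phenyl]{3-[4-(benzyloxy)benzyl]-2-(2-{5-(benzyloxy)-2-[4-(benzyloxy)benzyl]phenyl}ethyl)-4-methoxy-6-(trimethylsilyloxy)phenyl}methanone | COc1cc(O[Si](C)(C)C)c(C(=O)c2ccc(OCc3ccccc3)cc2)c(CCc2cc(OCc3ccccc3)ccc2Cc2ccc(OCc3ccccc3)cc2)c1Cc1ccc(OCc2ccccc2)cc1 | intermediate (not isolated)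
20 | [4-(benzyloxy)phenyl]{3-[4-(benzyloxy)benzyl]-2-(2-{5-(benzyloxy)-2-[4-(benzyloxy)benzyl]phenyl}ethyl)-6-hydroxy-4-methoxyphenyl}methanone | COc1cc(O)c(C(=O)c2ccc(OCc3ccccc3)cc2)c(CCc2cc(OCc3ccccc3)ccc2Cc2ccc(OCc3ccccc3)cc2)c1Cc1ccc(OCc2ccccc2)cc1 | intermediate
21 | {6-hydroxy-3-(4-hydroxybenzyl)-2-{2-[5-hydroxy-2-(4-hydroxybenzyl)phenyl]ethyl}-4-methoxyphenyl}(4-hydroxyphenyl)methanone | COc1cc(O)c(C(=O)c2ccc(O)cc2)c(CCc2cc(O)ccc2Cc2ccc(O)cc2)c1Cc1ccc(O)cc1 | intermediate (not isolated)
22 | 2,4-bis(4-hydroxybenzyl)-3-{2-[5-hydroxy-2-(4-hydroxybenzyl)phenyl]ethyl}-5-methoxyphenol | COc1cc(O)c(Cc2ccc(O)cc2)c(CCc2cc(O)ccc2Cc2ccc(O)cc2)c1Cc1ccc(O)cc1 | target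

## Step count and risks

Total steps: 11. Longest linear sequence: 8 steps (steps 1–6, 10, 11). The diene branch (steps 7–9) runs in parallel.

**Step 10 (key step).** The cycloaddition may be too slow. It joins a benzyl-bearing diene terminus to an alkyl-bearing β-carbon of an aryl ynone that is deactivated by its para-benzyloxy donor. Thermal decomposition or protodesilylation of the diene, [2+2] addition at the ketene acetal, or loss of silanol in place of methanol during aromatization could then compete. The fallback sets out from alkyne 9. Formylation (n-BuLi, then DMF) would give 5-{5-(benzyloxy)-2-[4-(benzyloxy)benzyl]phenyl}pent-2-ynal F1, a smaller and more electrophilic dienophile. It should undergo the same cycloaddition with 17 at lower temperature, and the same acid work-up would give 3-[4-(benzyloxy)benzyl]-2-(2-{5-(benzyloxy)-2-[4-(benzyloxy)benzyl]phenyl}ethyl)-6-hydroxy-4-methoxybenzaldehyde F2. Excess 4-(benzyloxy)phenylmagnesium bromide would add to F2 to give the diarylcarbinol 4-[4-(benzyloxy)benzyl]-3-(2-{5-(benzyloxy)-2-[4-(benzyloxy)benzyl]phenyl}ethyl)-2-{[4-(benzyloxy)phenyl](hydroxy)methyl}-5-methoxyphenol F3. Under the hydrogenation conditions of step 11, F3 would lose its benzylic hydroxyl and the four benzyl groups, and the route is rejoined at 22.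

**Step 11.** Benzyl ether cleavage should be fast, but deoxygenation may stall. The carbonyl is flanked by the hydroxyl and the bridge, is twisted out of the plane of ring A, and after debenzylation is a poorly electrophilic vinylogous acid. Acid-induced Friedel–Crafts closure of the diarylmethyl cation onto ring B is a further possibility. The fallback sets out from 20 and separates the two tasks. Ionic hydrogenation (Et3SiH, CF3CO2H, CH2Cl2, 0 °C) would reduce the ketone in solution through the donor-stabilized cation, with excess silane as trap. It would give 2,4-bis[4-(benzyloxy)benzyl]-3-(2-{5-(benzyloxy)-2-[4-(benzyloxy)benzyl]phenyl}ethyl)-5-methoxyphenol F4. Neutral hydrogenolysis (H2, Pd/C, EtOAc/MeOH) would then give 22. Partial loss of benzyl groups in the acid step would be harmless.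

**Step 9.** γ-Deprotonation may be incomplete, the new C3=C4 double bond may form with poor geometric control (the 3E isomer cannot reach a reactive s-cis form), and the ketene acetal may hydrolyse during isolation. The fallback sets out from 14 and uses a more electron-rich diene.
- Soft enolization (TMSCl, Et3N) would give methyl (2Z)-5-[4-(benzyloxy)phenyl]-3-(trimethylsilyloxy)pent-2-enoate F5.
- LDA and TMSCl would convert F5 into (1Z,3Z)-5-[4-(benzyloxy)phenyl]-1-methoxy-1,3-bis(trimethylsilyloxy)penta-1,3-diene F6.
- Cycloaddition of F6 with 11 and acid work-up would give the resorcinol ketone [4-(benzyloxy)phenyl]{3-[4-(benzyloxy)benzyl]-2-(2-{5-(benzyloxy)-2-[4-(benzyloxy)benzyl]phenyl}ethyl)-4,6-dihydroxyphenyl}methanone F7.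
- Methylation (MeI, K2CO3, acetone) should occur only at the hydroxyl para to the carbonyl, because the ortho hydroxyl is tied up in a hydrogen bond. This returns the route to 20.

**Step 1.** The ortho-formyl boronic acid may undergo protodeboronation under basic conditions, and the electron-rich benzyl chloride may be lost to solvolysis or homocoupling. The fallback sets out from 1. Reduction with NaBH4 would give the cyclic hemiester 5-(benzyloxy)-1,3-dihydro-2,1-benzoxaborol-1-ol F8, which resists protodeboronation better. Suzuki–Miyaura coupling of F8 with 2 would give alcohol 4 directly, so the route is rejoined at 4 with the same step count.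

## Further compounds

F1 | step 10 | 5-{5-(benzyloxy)-2-[4-(benzyloxy)benzyl]phenyl}pent-2-ynal | O=CC#CCCc1cc(OCc2ccccc2)ccc1Cc1ccc(OCc2ccccc2)cc1
F2 | step 10 | 3-[4-(benzyloxy)benzyl]-2-(2-{5-(benzyloxy)-2-[4-(benzyloxy)benzyl]phenyl}ethyl)-6-hydroxy-4-methoxybenzaldehyde | COc1cc(O)c(C=O)c(CCc2cc(OCc3ccccc3)ccc2Cc2ccc(OCc3ccccc3)cc2)c1Cc1ccc(OCc2ccccc2)cc1
F3 | step 10 | 4-[4-(benzyloxy)benzyl]-3-(2-{5-(benzyloxy)-2-[4-(benzyloxy)benzyl]phenyl}ethyl)-2-{[4-(benzyloxy)phenyl](hydroxy)methyl}-5-methoxyphenol (racemic) | COc1cc(O)c(C(O)c2ccc(OCc3ccccc3)cc2)c(CCc2cc(OCc3ccccc3)ccc2Cc2ccc(OCc3ccccc3)cc2)c1Cc1ccc(OCc2ccccc2)cc1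
F4 | step 11 | 2,4-bis[4-(benzyloxy)benzyl]-3-(2-{5-(benzyloxy)-2-[4-(benzyloxy)benzyl]phenyl}ethyl)-5-methoxyphenol | COc1cc(O)c(Cc2ccc(OCc3ccccc3)cc2)c(CCc2cc(OCc3ccccc3)ccc2Cc2ccc(OCc3ccccc3)cc2)c1Cc1ccc(OCc2ccccc2)cc1
F5 | step 9 | methyl (2Z)-5-[4-(benzyloxy)phenyl]-3-(trimethylsilyloxy)pent-2-enoate | COC(=O)/C=C(\O[Si](C)(C)C)CCc1ccc(OCc2ccccc2)cc1
F6 | step 9 | (1Z,3Z)-5-[4-(benzyloxy)phenyl]-1-methoxy-1,3-bis(trimethylsilyloxy)penta-1,3-diene | CO/C(O[Si](C)(C)C)=C/C(O[Si](C)(C)C)=C/Cc1ccc(OCc2ccccc2)cc1
F7 | step 9 | [4-(benzyloxy)phenyl]{3-[4-(benzyloxy)benzyl]-2-(2-{5-(benzyloxy)-2-[4-(benzyloxy)benzyl]phenyl}ethyl)-4,6-dihydroxyphenyl}methanone | Oc1cc(O)c(C(=O)c2ccc(OCc3ccccc3)cc2)c(CCc2cc(OCc3ccccc3)ccc2Cc2ccc(OCc3ccccc3)cc2)c1Cc1ccc(OCc2ccccc2)cc1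
F8 | step 1 | 5-(benzyloxy)-1,3-dihydro-2,1-benzoxaborol-1-ol | OB1OCc2cc(OCc3ccccc3)ccc21
A1 | alternative 1 | 1-(benzyloxy)-2,4-bis{[4-(benzyloxy)phenyl](hydroxy)methyl}-3-[2-(5-(benzyloxy)-2-{[4-(benzyloxy)phenyl](hydroxy)methyl}phenyl)ethyl]-5-methoxybenzene (diastereomer mixture) | COc1cc(OCc2ccccc2)c(C(O)c2ccc(OCc3ccccc3)cc2)c(CCc2cc(OCc3ccccc3)ccc2C(O)c2ccc(OCc3ccccc3)cc2)c1C(O)c1ccc(OCc2ccccc2)cc1
A2 | alternative 1 | 4-(benzyloxy)-2-{2-[5-(benzyloxy)-2-formylphenyl]ethyl}-6-methoxybenzene-1,3-dicarbaldehyde | COc1cc(OCc2ccccc2)c(C=O)c(CCc2cc(OCc3ccccc3)ccc2C=O)c1C=O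
A3 | alternative 1 | 4-(benzyloxy)phenylmagnesium bromide | Br[Mg]c1ccc(OCc2ccccc2)cc1
A4 | alternative 2 | 2-[1-{3-(benzyloxy)-2,6-bis[4-(benzyloxy)benzyl]-5-methoxyphenyl}-2-{5-(benzyloxy)-2-[4-(benzyloxy)benzyl]phenyl}ethyl]-4,4,5,5-tetramethyl-1,3,2-dioxaborolane (racemic) | COc1cc(OCc2ccccc2)c(Cc2ccc(OCc3ccccc3)cc2)c(C(Cc2cc(OCc3ccccc3)ccc2Cc2ccc(OCc3ccccc3)cc2)B2OC(C)(C)C(C)(C)O2)c1Cc1ccc(OCc2ccccc2)cc1
A5 | alternative 2 | {3-(benzyloxy)-2,6-bis[4-(benzyloxy)benzyl]-5-methoxyphenyl}lithium | COc1cc(OCc2ccccc2)c(Cc2ccc(OCc3ccccc3)cc2)c([Li])c1Cc1ccc(OCc2ccccc2)cc1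
A6 | alternative 2 | 5-(benzyloxy)-2-[4-(benzyloxy)benzyl]phenyl trifluoromethanesulfonate | O=S(=O)(Oc1cc(OCc2ccccc2)ccc1Cc1ccc(OCc2ccccc2)cc1)C(F)(F)F
A7 | alternative 2 | 2-ethenyl-4,4,5,5-tetramethyl-1,3,2-dioxaborolane | C=CB1OC(C)(C)C(C)(C)O1
A8 | alternative 3 | 4,6-bis[4-(benzyloxy)benzyl]-5-(2-{5-(benzyloxy)-2-[4-(benzyloxy)benzyl]phenyl}ethyl)cyclohexane-1,3-dione (diastereomer mixture) | O=C1CC(=O)C(Cc2ccc(OCc3ccccc3)cc2)C(CCc2cc(OCc3ccccc3)ccc2Cc2ccc(OCc3ccccc3)cc2)C1Cc1ccc(OCc2ccccc2)cc1
A9 | alternative 3 | methyl 2,4-bis[4-(benzyloxy)benzyl]-3-(2-{5-(benzyloxy)-2-[4-(benzyloxy)benzyl]phenyl}ethyl)-5-oxohexanoate (diastereomer mixture) | COC(=O)C(Cc1ccc(OCc2ccccc2)cc1)C(CCc1cc(OCc2ccccc2)ccc1Cc1ccc(OCc2ccccc2)cc1)C(Cc1ccc(OCc2ccccc2)cc1)C(C)=O
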